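**Retrosynthetic overview**

1. Ring numbering: C1 (C=O next to the ring CH), C2 (C–OH), C3 (side chain), C4 (C=O), C5 (C–OMe), C6 (CH). Target 19 ⇐ Teuber oxidation at C1 of resorcinol 18, which already carries the oxygens at C2, C4 and C5.
2. 18 ⇐ one-pot [3+3] benzannulation that forms C1–C2 and C4–C5 and so closes the only ring: alkylmalonyl dichloride 11 (C2–C3–C4) plus metalated allyl methyl ether (C5–C6–C1).
3. Enabling feature: in the quinone ring the alkyl-bearing C3 lies between two oxygenated carbons C2 and C4, a hidden and constitutionally symmetric alkylmalonyl unit, and C5(OMe)–C6(H)–C1 is a 1-methoxyallyl unit; the symmetry makes the α/γ ambiguity of the allyl nucleophile irrelevant.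
4. 11 ⇐ malonic ester alkylation with bromide 6; 6 ⇐ skipped diyne 4 (copper-mediated coupling of 2 and 3) and Lindlar semi-hydrogenation, which sets both Z-alkenes.

Key step: step 8

Remark: compounds 1, 3, 7 and 12 are taken as commercial; the 2-hydroxy-1,4-quinone written for 19 and its 4-hydroxy-1,2-quinone tautomer are one compound, so either mode of the final oxidation gives 19.

**Route**

Step 1
Reactants: 1 hex-2-yn-1-ol
Product: 2 1-bromohex-2-yne
Conditions: PBr3, pyridine (cat.), Et2O, 0 °C to rt
Reagents that add atoms: phosphorus tribromide, BrP(Br)Br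
Why: Bromination of a primary propargylic alcohol with PBr3 (SN2 displacement of the phosphite ester by bromide) should give the bromide without allenic rearrangement.

Step 2
Reactants: 2 1-bromohex-2-yne; 3 non-8-yn-1-ol
Product: 4 pentadeca-8,11-diyn-1-ol
Conditions: CuI, NaI, Cs2CO3, DMF, rt
Reagents that add atoms: none
Why: Copper-mediated alkylation of a terminal alkyne by a propargylic halide under carbonate base should give the skipped 1,4-diyne, the free hydroxyl being tolerated.

Step 3
Reactants: 4 pentadeca-8,11-diyn-1-ol
Product: 5 (8Z,11Z)-pentadeca-8,11-dien-1-ol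
Conditions: H2 (1 atm), Pd/CaCO3 poisoned with Pb(OAc)2 (Lindlar catalyst), quinoline, EtOAc, rt, stopped after 2 equiv H2
Reagents that add atoms: none
Why: Lindlar semi-hydrogenation delivers hydrogen syn on the poisoned palladium surface, which should set both the 8Z and the 11Z double bond.

Step 4
Reactants: 5 (8Z,11Z)-pentadeca-8,11-dien-1-ol
Product: 6 (8Z,11Z)-1-bromopentadeca-8,11-diene
Conditions: CBr4, PPh3, CH2Cl2, 0 °C
Reagents that add atoms: tetrabromomethane, BrC(Br)(Br)Br
Why: The Appel reaction converts the primary alcohol into the bromide under neutral conditions that should leave the skipped Z,Z-diene untouched.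

Step 5
Reactants: 6 (8Z,11Z)-1-bromopentadeca-8,11-diene; 7 dimethyl malonate
Product: 9 dimethyl 2-[(8Z,11Z)-pentadeca-8,11-dien-1-yl]malonate, via sodium dimethyl malonate 8 (not isolated)
Conditions: 7 (3 equiv), NaH, THF/DMF, 0 °C; then 6, NaI (cat.), 60 °C
Reagents that add atoms: none
Why: Malonic ester synthesis: SN2 alkylation of the sodium enolate by the primary bromide should proceed cleanly, the excess of malonate suppressing dialkylation.

Step 6
Reactants: 9 dimethyl 2-[(8Z,11Z)-pentadeca-8,11-dien-1-yl]malonate
Product: 10 2-[(8Z,11Z)-pentadeca-8,11-dien-1-yl]malonic acid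
Conditions: KOH, MeOH/THF/H2O, rt; then 1 M HCl, 0 °C
Reagents that add atoms: potassium hydroxide, [K+].[OH-]
Why: Saponification of both methyl esters at room temperature and acidification in the cold should give the malonic acid without decarboxylation.

Step 7
Reactants: 10 2-[(8Z,11Z)-pentadeca-8,11-dien-1-yl]malonic acid
Product: 11 2-[(8Z,11Z)-pentadeca-8,11-dien-1-yl]malonyl dichloride
Conditions: (COCl)2, DMF (cat.), CH2Cl2, 0 °C to rt; evaporated and used crude
Reagents that add atoms: oxalyl chloride, ClC(=O)C(=O)Cl
Why: Acid chloride formation through the catalytic chloroiminium (Vilsmeier-type) species gives only gaseous by-products, so the dichloride should be usable without purification.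

Step 8
Reactants: 11 2-[(8Z,11Z)-pentadeca-8,11-dien-1-yl]malonyl dichloride; 12 allyl methyl ether
Product: 18 4-methoxy-2-[(8Z,11Z)-pentadeca-8,11-dien-1-yl]benzene-1,3-diol, via 1-methoxyallyllithium 13 (not isolated), via (Z)-3-methoxyallylzinc chloride 14 (not isolated), via keto acid chloride 15 (not isolated), via acylketene 16 (not isolated), via cyclohexadienone 17 (not isolated)
Conditions: 12, sBuLi, THF, −78 °C; ZnCl2, −78 °C; added slowly to 11, THF/Et2O, −78 °C; then Et3N, −78 °C to 40 °C; aq. HCl work-up
Reagents that add atoms: none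
Why: Proposed new method: zinc reagent 14 should acylate one acid chloride of 11 with allyl transposition at its oxygen-bearing carbon (bond C4–C5) to give 15, Et3N should then eliminate HCl to acylketene 16 and enolise its ketone towards C5, and the resulting dienylketene should close bond C1–C2 to cyclohexadienone 17, which tautomerises to arene 18. The closest known reaction types are the [3+3] cyclocondensation of malonyl dichloride with 2-alkoxypropenes to phloroglucinol monoethers, the acylation of γ-alkoxyallyl and other allylic zinc reagents by acid chlorides at the substituted terminus, and the dienylketene-to-phenol electrocyclisation that ends the Danheiser and Moore benzannulations. The single ring closed here, the future quinone ring, forms by a thermal disrotatory 6π-electrocyclisation of the dienylketene (equivalently a six-membered γ-C-acylation of the dienolate), because closure at the α-carbon or at oxygen would need a four-membered ring. No stereocentre remains: the two stereocentres of 15 are lost on enolisation and aromatisation, and the Z-alkenes of the side chain are not touched. The step needs mono-acylation of 11 and convergence of the ambident allyl nucleophile; inverse addition of one equivalent of 14 at −78 °C serves the first, and the constitutional symmetry of the alkylmalonyl unit secures the second, since acylation at the oxygen-bearing or at the CH2 terminus leads after ring closure to the same arene 18.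

Step 9
Reactants: 18 4-methoxy-2-[(8Z,11Z)-pentadeca-8,11-dien-1-yl]benzene-1,3-diol
Product: 19 sorgoleone-360
Conditions: (KSO3)2NO (Fremy's salt), KH2PO4, H2O/acetone, 0 °C to rt
Reagents that add atoms: potassium nitrosodisulfonate (Fremy's salt), [K+].[K+].[O]N(S(=O)(=O)[O-])S(=O)(=O)[O-]
Why: Teuber oxidation: the phenoxyl radical should be captured by a second nitroxyl at C1, the only free position para to one hydroxyl (C4–OH) and ortho to the other, and loss of imidodisulfonate should give the hydroxyquinone.

**Compound list**

1 | hex-2-yn-1-ol | CCCC#CCO | starting material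
2 | 1-bromohex-2-yne | CCCC#CCBr | intermediate
3 | non-8-yn-1-ol | C#CCCCCCCCO | starting material
4 | pentadeca-8,11-diyn-1-ol | CCCC#CCC#CCCCCCCCO | intermediate
5 | (8Z,11Z)-pentadeca-8,11-dien-1-ol | CCC/C=C\C/C=C\CCCCCCCO | intermediate
6 | (8Z,11Z)-1-bromopentadeca-8,11-diene | CCC/C=C\C/C=C\CCCCCCCBr | intermediate
7 | dimethyl malonate | COC(=O)CC(=O)OC | starting material
8 | sodium dimethyl malonate (sodium enolate of 7) | [Na+].COC(=O)[CH-]C(=O)OC | intermediate (not isolated)
9 | dimethyl 2-[(8Z,11Z)-pentadeca-8,11-dien-1-yl]malonate | CCC/C=C\C/C=C\CCCCCCCC(C(=O)OC)C(=O)OC | intermediate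
10 | 2-[(8Z,11Z)-pentadeca-8,11-dien-1-yl]malonic acid | CCC/C=C\C/C=C\CCCCCCCC(C(=O)O)C(=O)O | intermediate
11 | 2-[(8Z,11Z)-pentadeca-8,11-dien-1-yl]malonyl dichloride | CCC/C=C\C/C=C\CCCCCCCC(C(=O)Cl)C(=O)Cl | intermediate
12 | allyl methyl ether (3-methoxyprop-1-ene) | COCC=C | starting material
13 | 1-methoxyallyllithium | [Li]C(OC)C=C | intermediate (not isolated)
14 | (Z)-3-methoxyallylzinc chloride | CO/C=C\C[Zn]Cl | intermediate (not isolated)
15 | 4-methoxy-3-oxo-2-[(8Z,11Z)-pentadeca-8,11-dien-1-yl]hex-5-enoyl chloride (keto acid chloride, mixture of diastereomers) | CCC/C=C\C/C=C\CCCCCCCC(C(=O)Cl)C(=O)C(OC)C=C | intermediate (not isolated)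
16 | 4-methoxy-2-[(8Z,11Z)-pentadeca-8,11-dien-1-yl]hexa-1,5-diene-1,3-dione (acylketene, racemic) | CCC/C=C\C/C=C\CCCCCCCC(=C=O)C(=O)C(OC)C=C | intermediate (not isolated)
17 | 3-hydroxy-4-methoxy-2-[(8Z,11Z)-pentadeca-8,11-dien-1-yl]cyclohexa-2,4-dien-1-one | CCC/C=C\C/C=C\CCCCCCCC1=C(O)C(OC)=CCC1=O | intermediate (not isolated)
18 | 4-methoxy-2-[(8Z,11Z)-pentadeca-8,11-dien-1-yl]benzene-1,3-diol | CCC/C=C\C/C=C\CCCCCCCc1c(O)ccc(OC)c1O | intermediate
19 | sorgoleone-360, 2-hydroxy-5-methoxy-3-[(8Z,11Z)-pentadeca-8,11-dien-1-yl]cyclohexa-2,5-diene-1,4-dione | CCC/C=C\C/C=C\CCCCCCCC1=C(O)C(=O)C=C(OC)C1=O | target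

**Step count**

Total step count: 9. Longest linear sequence: 9 steps (1 → 2 → 4 → 5 → 6 → 9 → 10 → 11 → 18 → 19).

**Steps most likely to fail**

Step 8 (key step). The zinc reagent may acylate both acid chlorides of 11 or add to the newly formed ketone. The acylketene may dimerise before it enolises. The γ-acylated isomer may close a five-membered ring through the central carbon of its enol ether if acid is present. The fallback uses known chemistry, sets out from bromide 6 and comes back at resorcinol 18, so that steps 5 to 7 are not needed. Commercial 4-methoxybenzene-1,3-diol F1 is protected with MOMCl and iPr2NEt in CH2Cl2 to give 1-methoxy-2,4-bis(methoxymethoxy)benzene F2. Directed ortho-lithiation with nBuLi in THF at 0 °C should occur at the position between the two MOM ethers, and alkylation of the aryllithium with 6 (CuI cat. if needed) should give 1-methoxy-2,4-bis(methoxymethoxy)-3-[(8Z,11Z)-pentadeca-8,11-dien-1-yl]benzene F3. HCl in MeOH removes both MOM groups and returns 18.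

Step 9. The nitroxyl may attack the methoxy-bearing carbon para to the C2 hydroxyl with loss of methanol, abstract hydrogen from the doubly allylic CH2 of the side chain, or over-oxidise the hydroxyquinone. The fallback sets out from 18 and comes back at 19 without a radical oxidant. Vilsmeier–Haack formylation (POCl3, DMF, 0 °C) at the same uniquely activated position should give 2,4-dihydroxy-5-methoxy-3-[(8Z,11Z)-pentadeca-8,11-dien-1-yl]benzaldehyde F4. Dakin oxidation (H2O2, H3BO3, H2SO4 cat., THF) should convert the aldehyde into 5-methoxy-3-[(8Z,11Z)-pentadeca-8,11-dien-1-yl]benzene-1,2,4-triol F5. This hydroxyhydroquinone should be oxidised by air in EtOAc over aqueous NaHCO3 to 19.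

Step 3. Over-reduction of one or both alkenes and Z-to-E isomerisation on palladium would give mixtures that cannot be separated. The fallback sets out from diynol 4 and comes back at dienol 5 without hydrogen gas. Hydroboration with dicyclohexylborane (3.3 equiv, from BH3·SMe2 and cyclohexene, THF, 0 °C; one equivalent is taken up by the hydroxyl) should give the tris(dicyclohexylboryl) syn-adduct F6 as a mixture of regioisomers. Protonolysis of its two alkenyl–boron bonds with AcOH occurs with retention, and buffered H2O2 work-up removes the boron residues to give 5.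

**Further compounds**

F1 | step 8 | 4-methoxybenzene-1,3-diol | COc1ccc(O)cc1O
F2 | step 8 | 1-methoxy-2,4-bis(methoxymethoxy)benzene | COCOc1ccc(OC)c(OCOC)c1
F3 | step 8 | 1-methoxy-2,4-bis(methoxymethoxy)-3-[(8Z,11Z)-pentadeca-8,11-dien-1-yl]benzene | CCC/C=C\C/C=C\CCCCCCCc1c(OCOC)ccc(OC)c1OCOC
F4 | step 9 | 2,4-dihydroxy-5-methoxy-3-[(8Z,11Z)-pentadeca-8,11-dien-1-yl]benzaldehyde | CCC/C=C\C/C=C\CCCCCCCc1c(O)c(C=O)cc(OC)c1O
F5 | step 9 | 5-methoxy-3-[(8Z,11Z)-pentadeca-8,11-dien-1-yl]benzene-1,2,4-triol | CCC/C=C\C/C=C\CCCCCCCc1c(O)c(O)cc(OC)c1O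
F6 | step 3 | tris(dicyclohexylboryl) syn-hydroboration adduct of 4 (one regioisomer drawn) | C1CCCCC1B(C1CCCCC1)OCCCCCCC/C(B(C1CCCCC1)C1CCCCC1)=C\C/C=C(\CCC)B(C1CCCCC1)C1CCCCC1
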